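## Retrosynthetic overview

1. Target 23 ← 22 ← 21 by saturating two C3=C4 bonds and removing two benzyl ethers. 21 ← bis(2-ethoxy-2H-chromene) 19 + 2 PhB(OH)2 by a twofold enantioselective nickel phenylation. The feature used: in each pyran ring the stereocentre C2 carries an unsubstituted phenyl group and is bonded to the ring oxygen O1, so C2 can be held as an acetal (benzopyrylium-type) carbon that accepts phenyl from boron.
2. 19 ← 8,6'-methylene-bridged bis(coumarin) 17, by iBu2AlH half-reduction and ethanol acetalisation.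
3. 17 ← C8–CH2 bond: aryllithium 10 (C2 of 5-methoxyresorcinol, between the oxygens that become O1 and O7 of the 8-linked unit) adds to coumarin-6-carbaldehyde 7, whose formyl carbon becomes the bridge.
4. 7 ← 2,4,6-trihydroxybenzaldehyde. The 6-position is fixed by phenol-directed ortho-formylation from the 5-OH, whose only free ortho carbon is C6.
5. Ring order: pyranone ring of the 6-linked unit (step 2), then pyranone ring of the 8-linked unit (step 10). The key step closes no ring.

Key step: step 13

The TADDOL-derived phosphonite is defined as the ligand enantiomer that gives the (2S) centres; the sense of induction would be checked on a monomeric model acetal to decide which enantiomer is used.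

## Route

Step 1
Reactants: 1 aldehyde 2,4,6-trihydroxybenzaldehyde
Product: 2 aldehyde 4-(benzyloxy)-2,6-dihydroxybenzaldehyde
Conditions: BnBr (1.0 equiv), K2CO3 (1.0 equiv), DMF, 0 °C → rt
Reagents that add atoms: benzyl bromide, BrCc1ccccc1
Why: Williamson etherification; the 4-OH is the only hydroxyl not hydrogen-bonded to the formyl group and is the most acidic, so one equivalent of base and halide should alkylate it selectively.

Step 2
Reactants: 2 aldehyde 4-(benzyloxy)-2,6-dihydroxybenzaldehyde; 3 ylide ethyl (triphenylphosphoranylidene)acetate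
Product: 5 coumarin 7-(benzyloxy)-5-hydroxy-2H-chromen-2-one, via cinnamate ester 4 (not isolated)
Conditions: PhNEt2, reflux
Reagents that add atoms: none
Why: Wittig olefination with the stabilised ylide, then thermal E/Z equilibration and lactonisation of the Z-hydroxycinnamate; the two ortho hydroxyls are equivalent, so only one coumarin can form.

Step 3
Reactants: 5 coumarin 7-(benzyloxy)-5-hydroxy-2H-chromen-2-one
Product: 6 aldehyde 7-(benzyloxy)-5-hydroxy-2-oxo-2H-chromene-6-carbaldehyde
Conditions: MgCl2, Et3N, (CH2O)n, MeCN, reflux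
Reagents that add atoms: paraformaldehyde (as formaldehyde), C=O
Why: Casnati–Skattebøl ortho-formylation delivers formaldehyde from the magnesium phenoxide only to a carbon ortho to the free phenol, and C6 is the single free ortho position of the 5-OH (the other is the ring fusion C4a), which fixes the 6-regiochemistry.

Step 4
Reactants: 6 aldehyde 7-(benzyloxy)-5-hydroxy-2-oxo-2H-chromene-6-carbaldehyde
Product: 7 aldehyde 7-(benzyloxy)-5-methoxy-2-oxo-2H-chromene-6-carbaldehyde
Conditions: MeI, K2CO3, DMF, 40 °C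
Reagents that add atoms: iodomethane, CI
Why: Williamson methylation of the chelated 5-OH in a dipolar solvent; it is the only acidic group present.

Step 5
Reactants: 8 phenol 5-methoxyresorcinol
Product: 9 arene 1-methoxy-3,5-bis(methoxymethoxy)benzene
Conditions: NaH (2.2 equiv), MOMCl (2.2 equiv), DMF, 0 °C → rt
Reagents that add atoms: chloromethyl methyl ether, COCCl
Why: O-alkylation of both phenoxides gives the bis(MOM) ether, whose two OMOM groups will direct metalation to the carbon between them.

Step 6
Reactants: 9 arene 1-methoxy-3,5-bis(methoxymethoxy)benzene; 7 aldehyde 7-(benzyloxy)-5-methoxy-2-oxo-2H-chromene-6-carbaldehyde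
Product: 11 carbinol 7-(benzyloxy)-6-{hydroxy[4-methoxy-2,6-bis(methoxymethoxy)phenyl]methyl}-5-methoxy-2H-chromen-2-one (racemic), via aryllithium 10 (not isolated)
Conditions: n-BuLi (1.05 equiv), THF, 0 °C; then added to 7 in THF, −78 °C; then H2O (pH 7 buffer)
Reagents that add atoms: none
Why: directed ortho-metalation should occur at the carbon flanked by both OMOM groups (stronger directors than OMe), and at −78 °C with inverse addition the aryllithium should add to the aldehyde much faster than to the lactone; the carbinol centre forms racemic and is removed in step 7.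

Step 7
Reactants: 11 carbinol 7-(benzyloxy)-6-{hydroxy[4-methoxy-2,6-bis(methoxymethoxy)phenyl]methyl}-5-methoxy-2H-chromen-2-one
Product: 13 diphenol 7-(benzyloxy)-6-(2,6-dihydroxy-4-methoxybenzyl)-5-methoxy-2H-chromen-2-one, via bis(MOM) diarylmethane 12 (not isolated)
Conditions: Et3SiH, CF3CO2H, CH2Cl2, −20 → 0 °C; then HCl, MeOH, 40 °C
Reagents that add atoms: none
Why: ionic hydrogenation, in which the strongly oxygen-stabilised diarylmethyl cation is trapped by hydride from Et3SiH, followed by acid methanolysis of the MOM acetals with methanol capturing the formaldehyde unit as dimethoxymethane.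

Step 8
Reactants: 13 diphenol 7-(benzyloxy)-6-(2,6-dihydroxy-4-methoxybenzyl)-5-methoxy-2H-chromen-2-one
Product: 14 aldehyde 3-{[7-(benzyloxy)-5-methoxy-2-oxo-2H-chromen-6-yl]methyl}-2,4-dihydroxy-6-methoxybenzaldehyde
Conditions: POCl3 (1.2 equiv), DMF, MeCN, 0 °C → rt; then H2O, 40 °C
Reagents that add atoms: N,N-dimethylformamide, CN(C)C=O; water, O
Why: Vilsmeier–Haack formylation; the free resorcinol ring is by far the most nucleophilic arene, its two open positions are equivalent by symmetry, and the iminium salt formed deactivates the ring against a second formylation.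

Step 9
Reactants: 14 aldehyde 3-{[7-(benzyloxy)-5-methoxy-2-oxo-2H-chromen-6-yl]methyl}-2,4-dihydroxy-6-methoxybenzaldehyde
Product: 15 aldehyde 4-(benzyloxy)-3-{[7-(benzyloxy)-5-methoxy-2-oxo-2H-chromen-6-yl]methyl}-2-hydroxy-6-methoxybenzaldehyde
Conditions: BnBr (1.05 equiv), K2CO3 (1.1 equiv), acetone, 45 °C
Reagents that add atoms: benzyl bromide, BrCc1ccccc1
Why: Williamson etherification selective for the hydroxyl para to the formyl group, because the ortho hydroxyl is held in a hydrogen bond to the carbonyl.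

Step 10
Reactants: 15 aldehyde 4-(benzyloxy)-3-{[7-(benzyloxy)-5-methoxy-2-oxo-2H-chromen-6-yl]methyl}-2-hydroxy-6-methoxybenzaldehyde; 3 ylide ethyl (triphenylphosphoranylidene)acetate
Product: 17 bis(coumarin) 7-(benzyloxy)-8-{[7-(benzyloxy)-5-methoxy-2-oxo-2H-chromen-6-yl]methyl}-5-methoxy-2H-chromen-2-one, via cinnamate ester 16 (not isolated)
Conditions: PhNEt2, reflux
Reagents that add atoms: none
Why: Wittig olefination and thermal lactonisation as in step 2; only the 2-OH is free, so the second pyranone ring closes onto the oxygen that becomes O1 of the 8-linked unit, and the existing coumarin is inert.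

Step 11
Reactants: 17 bis(coumarin) 7-(benzyloxy)-8-{[7-(benzyloxy)-5-methoxy-2-oxo-2H-chromen-6-yl]methyl}-5-methoxy-2H-chromen-2-one
Product: 18 bis(lactol) 7-(benzyloxy)-8-{[7-(benzyloxy)-2-hydroxy-5-methoxy-2H-chromen-6-yl]methyl}-5-methoxy-2H-chromen-2-ol (mixture at both C2)
Conditions: iBu2AlH (2.4 equiv), CH2Cl2, −78 °C; then aq KNaC4H4O6; crude product used directly
Reagents that add atoms: none
Why: half-reduction of each lactone with iBu2AlH at −78 °C should stop at the tetrahedral aluminium alkoxide, which gives the cyclic lactol on hydrolysis, as is known for coumarins; the ethers are untouched and the C2 configuration is irrelevant.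

Step 12
Reactants: 18 bis(lactol) 7-(benzyloxy)-8-{[7-(benzyloxy)-2-hydroxy-5-methoxy-2H-chromen-6-yl]methyl}-5-methoxy-2H-chromen-2-ol
Product: 19 bis(acetal) 7-(benzyloxy)-8-{[7-(benzyloxy)-2-ethoxy-5-methoxy-2H-chromen-6-yl]methyl}-2-ethoxy-5-methoxy-2H-chromene (mixture at both acetal carbons)
Conditions: EtOH, PPTS (5 mol %), 4 Å MS, 0 °C → rt; Et3N quench
Reagents that add atoms: ethanol, CCO
Why: acid-catalysed acetalisation through the 5,7-dioxygenated benzopyrylium ion, which ethanol captures at C2; the mild acid and basic quench protect the labile product.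

Step 13
Reactants: 19 bis(acetal) 7-(benzyloxy)-8-{[7-(benzyloxy)-2-ethoxy-5-methoxy-2H-chromen-6-yl]methyl}-2-ethoxy-5-methoxy-2H-chromene; 20 phenylboronic acid
Product: 21 bis(chromene) (2S)-7-(benzyloxy)-8-{[(2S)-7-(benzyloxy)-5-methoxy-2-phenyl-2H-chromen-6-yl]methyl}-5-methoxy-2-phenyl-2H-chromene
Conditions: Ni(cod)2 (10 mol %), TADDOL-derived P-phenyl phosphonite (12 mol %, whichever enantiomer leads to the 2S centres), PhB(OH)2 (3 equiv), dioxane/t-AmOH, 25–40 °C, no added base
Reagents that add atoms: phenylboronic acid (second molecule of 20), OB(O)c1ccccc1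
Why: Phenylboronic acid binds each ethoxy group and helps it leave while zerovalent nickel adds to the allylic C2–O bond, giving a divalent allylnickel species over C2–C4; the boron-bound ethoxide then promotes phenyl transfer from boron to nickel, and reductive elimination at C2 forms the C2–phenyl bond and returns zerovalent nickel, once at each acetal, so that two molecules of 20 are consumed per molecule of 19 and each delivers one phenyl group. The closest known reaction type is the nickel-catalysed enantioselective coupling of 2-alkoxy-2H-chromenes with arylboronic acids, applied here twice in one molecule. No ring is closed: the two new bonds are the exocyclic C2–C(phenyl) bonds on the two existing pyran rings. Each new C2 stereocentre is set by the chiral phosphonite on nickel, which decides the face of the allyl unit that receives phenyl; the acetal configurations are lost on ionisation, so the diastereomeric mixture 19 should converge, and because the two sites are set independently the minor sense of induction should end up mostly in the separable (2R,2S) and (2S,2R) diastereomers. The step needs C2 over C4 regioselectivity, which the substrate secures because bond formation at C2 leaves C3=C4 conjugated with the arene and C4 is screened by the peri 5-methoxy group; it also needs fast ionisation, which the 5,7-dioxygenated ring provides by stabilising the benzopyrylium character.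

Step 14
Reactants: 21 bis(chromene) (2S)-7-(benzyloxy)-8-{[(2S)-7-(benzyloxy)-5-methoxy-2-phenyl-2H-chromen-6-yl]methyl}-5-methoxy-2-phenyl-2H-chromene
Product: 22 bis(flavan) (2S)-7-(benzyloxy)-8-{[(2S)-7-(benzyloxy)-5-methoxy-2-phenylchroman-6-yl]methyl}-5-methoxy-2-phenylchromane
Conditions: H2 (1–3 atm), RhCl(PPh3)3 (10 mol %), PhMe/EtOH, 25 °C
Reagents that add atoms: none
Why: homogeneous hydrogenation with RhCl(PPh3)3 should reduce the cis-disubstituted C3=C4 bonds without hydrogenolysis of the allylic, benzylic C2–O bonds or the benzyl ethers, so both C2 centres keep their configuration (the descriptor stays S because phenyl still outranks C3).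

Step 15
Reactants: 22 bis(flavan) (2S)-7-(benzyloxy)-8-{[(2S)-7-(benzyloxy)-5-methoxy-2-phenylchroman-6-yl]methyl}-5-methoxy-2-phenylchromane
Product: 23 target (2S)-8-{[(2S)-7-hydroxy-5-methoxy-2-phenylchroman-6-yl]methyl}-5-methoxy-2-phenylchroman-7-ol
Conditions: H2 (1 atm), 10 % Pd/C, EtOAc/MeOH, 25 °C
Reagents that add atoms: none
Why: hydrogenolysis of the two aryl benzyl ethers over Pd/C under neutral conditions at 1 atm, where the flavan C2–O bond is cleaved far more slowly, should give the target with both stereocentres intact.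

## Compound list

1 | 2,4,6-trihydroxybenzaldehyde | O=Cc1c(O)cc(O)cc1O | starting material
2 | 4-(benzyloxy)-2,6-dihydroxybenzaldehyde | O=Cc1c(O)cc(OCc2ccccc2)cc1O | intermediate
3 | ethyl (triphenylphosphoranylidene)acetate | CCOC(=O)C=P(c1ccccc1)(c1ccccc1)c1ccccc1 | starting material
4 | ethyl 3-[4-(benzyloxy)-2,6-dihydroxyphenyl]prop-2-enoate (E/Z, not isolated) | CCOC(=O)C=Cc1c(O)cc(OCc2ccccc2)cc1O | intermediate
5 | 7-(benzyloxy)-5-hydroxy-2H-chromen-2-one | O=C1C=Cc2c(O)cc(OCc3ccccc3)cc2O1 | intermediate
6 | 7-(benzyloxy)-5-hydroxy-2-oxo-2H-chromene-6-carbaldehyde | O=C1C=Cc2c(O)c(C=O)c(OCc3ccccc3)cc2O1 | intermediate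
7 | 7-(benzyloxy)-5-methoxy-2-oxo-2H-chromene-6-carbaldehyde | O=C1C=Cc2c(OC)c(C=O)c(OCc3ccccc3)cc2O1 | intermediate
8 | 5-methoxyresorcinol | COc1cc(O)cc(O)c1 | starting material
9 | 1-methoxy-3,5-bis(methoxymethoxy)benzene | COCOc1cc(OC)cc(OCOC)c1 | intermediate
10 | [4-methoxy-2,6-bis(methoxymethoxy)phenyl]lithium (not isolated) | [Li]c1c(OCOC)cc(OC)cc1OCOC | intermediate
11 | 7-(benzyloxy)-6-{hydroxy[4-methoxy-2,6-bis(methoxymethoxy)phenyl]methyl}-5-methoxy-2H-chromen-2-one (racemic) | O=C1C=Cc2c(OC)c(C(O)c3c(OCOC)cc(OC)cc3OCOC)c(OCc3ccccc3)cc2O1 | intermediate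
12 | 7-(benzyloxy)-5-methoxy-6-[4-methoxy-2,6-bis(methoxymethoxy)benzyl]-2H-chromen-2-one (not isolated) | O=C1C=Cc2c(OC)c(Cc3c(OCOC)cc(OC)cc3OCOC)c(OCc3ccccc3)cc2O1 | intermediate
13 | 7-(benzyloxy)-6-(2,6-dihydroxy-4-methoxybenzyl)-5-methoxy-2H-chromen-2-one | O=C1C=Cc2c(OC)c(Cc3c(O)cc(OC)cc3O)c(OCc3ccccc3)cc2O1 | intermediate
14 | 3-{[7-(benzyloxy)-5-methoxy-2-oxo-2H-chromen-6-yl]methyl}-2,4-dihydroxy-6-methoxybenzaldehyde | O=Cc1c(O)c(Cc2c(OC)c3C=CC(=O)Oc3cc2OCc2ccccc2)c(O)cc1OC | intermediate
15 | 4-(benzyloxy)-3-{[7-(benzyloxy)-5-methoxy-2-oxo-2H-chromen-6-yl]methyl}-2-hydroxy-6-methoxybenzaldehyde | O=Cc1c(O)c(Cc2c(OC)c3C=CC(=O)Oc3cc2OCc2ccccc2)c(OCc2ccccc2)cc1OC | intermediate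
16 | ethyl 3-[4-(benzyloxy)-3-{[7-(benzyloxy)-5-methoxy-2-oxo-2H-chromen-6-yl]methyl}-2-hydroxy-6-methoxyphenyl]prop-2-enoate (E/Z, not isolated) | CCOC(=O)C=Cc1c(O)c(Cc2c(OC)c3C=CC(=O)Oc3cc2OCc2ccccc2)c(OCc2ccccc2)cc1OC | intermediate
17 | 7-(benzyloxy)-8-{[7-(benzyloxy)-5-methoxy-2-oxo-2H-chromen-6-yl]methyl}-5-methoxy-2H-chromen-2-one | O=C1C=Cc2c(OC)cc(OCc3ccccc3)c(Cc3c(OC)c4C=CC(=O)Oc4cc3OCc3ccccc3)c2O1 | intermediate
18 | 7-(benzyloxy)-8-{[7-(benzyloxy)-2-hydroxy-5-methoxy-2H-chromen-6-yl]methyl}-5-methoxy-2H-chromen-2-ol (mixture at both C2) | OC1C=Cc2c(OC)cc(OCc3ccccc3)c(Cc3c(OC)c4C=CC(O)Oc4cc3OCc3ccccc3)c2O1 | intermediate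
19 | 7-(benzyloxy)-8-{[7-(benzyloxy)-2-ethoxy-5-methoxy-2H-chromen-6-yl]methyl}-2-ethoxy-5-methoxy-2H-chromene (mixture at both acetal carbons) | CCOC1C=Cc2c(OC)cc(OCc3ccccc3)c(Cc3c(OC)c4C=CC(OCC)Oc4cc3OCc3ccccc3)c2O1 | intermediate
20 | phenylboronic acid | OB(O)c1ccccc1 | starting material
21 | (2S)-7-(benzyloxy)-8-{[(2S)-7-(benzyloxy)-5-methoxy-2-phenyl-2H-chromen-6-yl]methyl}-5-methoxy-2-phenyl-2H-chromene | COc1cc(OCc5ccccc5)c(Cc2c(OCc6ccccc6)cc3c(c2OC)C=C[C@@H](c2ccccc2)O3)c2c1C=C[C@@H](c1ccccc1)O2 | intermediate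
22 | (2S)-7-(benzyloxy)-8-{[(2S)-7-(benzyloxy)-5-methoxy-2-phenylchroman-6-yl]methyl}-5-methoxy-2-phenylchromane | COc1cc(OCc5ccccc5)c(Cc2c(OCc6ccccc6)cc3c(c2OC)CC[C@@H](c2ccccc2)O3)c2c1CC[C@@H](c1ccccc1)O2 | intermediate
23 | (2S)-8-{[(2S)-7-hydroxy-5-methoxy-2-phenylchroman-6-yl]methyl}-5-methoxy-2-phenylchroman-7-ol | COc1cc(O)c(Cc2c(O)cc3c(c2OC)CC[C@@H](c2ccccc2)O3)c2c1CC[C@@H](c1ccccc1)O2 | target

## Step count and risks

Total step count: 15. Longest linear sequence: 14 steps (steps 1–4 and 6–15).

**Step 13 (key step).** The electron-rich acetal may ionise under the boronic acid alone and be phenylated without nickel, which would give racemic material. The second arylation may also stall, or facial discrimination may be weak at the more hindered 8-linked unit. The fallback sets the stereocentres by ketone reduction and closes the rings by SN2 etherification. It sets out from bis(coumarin) 17: conjugate reduction of both C3=C4 bonds with [(Ph3P)CuH]6 in toluene should give the bis(chroman-2-one) F1. Opening of both lactones with MeNH(OMe)·HCl and AlMe3 should give the bis(Weinreb amide) bisphenol F2, and excess PhMgBr should then give the bis(3-aryl-1-phenylpropan-1-one) F3. Asymmetric transfer hydrogenation with RuCl[(R,R)-TsDPEN](p-cymene) and HCO2H/Et3N should give the (R,R)-bis(carbinol) F4. Twofold intramolecular Mitsunobu etherification (PPh3, DIAD, THF) should close both pyran rings with inversion and give the (2S,2S)-bis(flavan) dibenzyl ether 22, where the route is rejoined before step 15.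

**Step 6.** The aryllithium may attack the lactone carbonyl, or the congested addition that forms a tetra-ortho-substituted carbinol may stall. The fallback makes the bond by cross-coupling instead. Aldehyde 7 is reduced with NaBH4 (MeOH/THF, −20 °C) to the 6-(hydroxymethyl)coumarin F5 and converted with MsCl, Et3N and LiCl into the 6-(chloromethyl)coumarin F6. Aryllithium 10 (from 9) is transmetalated with ZnCl2 to the arylzinc chloride F7. Negishi coupling of F6 with F7 under Pd2(dba)3/SPhos in THF should give the bis(MOM) diarylmethane 12, which is then isolated and taken through the methanolic HCl stage of step 7 to 13.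

**Step 14.** A rhodium hydride may shift the C3=C4 bond towards O1 (to the 4H-chromene), which would erode the C2 centres, or the reduction may be sluggish. The fallback reduces the alkenes without a metal: diimide generated from 2-nitrobenzenesulfonylhydrazide and Et3N in CH2Cl2 should transfer H2 to both double bonds of 21 in a concerted syn fashion and give 22 directly; no new compound arises.

## Further compounds

F1 | step 13 | 7-(benzyloxy)-8-{[7-(benzyloxy)-5-methoxy-2-oxochroman-6-yl]methyl}-5-methoxychroman-2-one | O=C1CCc2c(OC)cc(OCc3ccccc3)c(Cc3c(OC)c4CCC(=O)Oc4cc3OCc3ccccc3)c2O1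
F2 | step 13 | bis(Weinreb amide) 3-[4-(benzyloxy)-3-({6-(benzyloxy)-4-hydroxy-2-methoxy-3-[3-(methoxy(methyl)amino)-3-oxopropyl]phenyl}methyl)-2-hydroxy-6-methoxyphenyl]-N-methoxy-N-methylpropanamide | CON(C)C(=O)CCc1c(OC)cc(OCc2ccccc2)c(Cc2c(OC)c(CCC(=O)N(C)OC)c(O)cc2OCc2ccccc2)c1O
F3 | step 13 | bis(ketone) 3-[4-(benzyloxy)-3-{[6-(benzyloxy)-4-hydroxy-2-methoxy-3-(3-oxo-3-phenylpropyl)phenyl]methyl}-2-hydroxy-6-methoxyphenyl]-1-phenylpropan-1-one | O=C(CCc1c(OC)cc(OCc2ccccc2)c(Cc2c(OC)c(CCC(=O)c3ccccc3)c(O)cc2OCc2ccccc2)c1O)c1ccccc1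
F4 | step 13 | (R,R)-bis(carbinol) (1R)-3-[4-(benzyloxy)-3-({6-(benzyloxy)-4-hydroxy-3-[(3R)-3-hydroxy-3-phenylpropyl]-2-methoxyphenyl}methyl)-2-hydroxy-6-methoxyphenyl]-1-phenylpropan-1-ol | O[C@H](CCc1c(OC)cc(OCc2ccccc2)c(Cc2c(OC)c(CC[C@@H](O)c3ccccc3)c(O)cc2OCc2ccccc2)c1O)c1ccccc1
F5 | step 6 | 7-(benzyloxy)-6-(hydroxymethyl)-5-methoxy-2H-chromen-2-one | O=C1C=Cc2c(OC)c(CO)c(OCc3ccccc3)cc2O1
F6 | step 6 | 7-(benzyloxy)-6-(chloromethyl)-5-methoxy-2H-chromen-2-one | O=C1C=Cc2c(OC)c(CCl)c(OCc3ccccc3)cc2O1
F7 | step 6 | [4-methoxy-2,6-bis(methoxymethoxy)phenyl]zinc chloride | Cl[Zn]c1c(OCOC)cc(OC)cc1OCOC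
F0 | step 14 | none | none
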